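**Retrosynthetic overview**
- The plan rests on ring A. It is a phloroglucinol nucleus whose three oxygens have different roles (O1 in the pyranone, O5 peri to C4=O, O7), with prenyl on C8 between C7 and C8a, C6 left as C–H and C4a carrying the carbonyl carbon.
- Ring B is made last. The O1–C2 bond comes from 6-endo closure of an o-hydroxyaryl aryloxy-ynone. The C4–C3 bond comes from a lithium aryloxyacetylide (hydroquinone plus trichloroethylene) and an aldehyde placed on C4a.
- Ring A is made first. Cutting C8a–C8, C7–C6 and C8a–C4a leads back to 3-ethoxycyclobutenone and a prenyl-substituted TIPS ynol ether. The vinylketene benzannulation delivers O1–H, O7–TIPS and O5–Et already differentiated.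
- The siloxyalkyne comes from prenyl bromide and ethynylmagnesium bromide, by oxidation of the lithium acetylide to the ynolate and O-silylation.
- Ring order: the outer aryl ring is bought, ring A is built, ring B is closed, then O5-ethyl and both silyl groups are removed.

Key step: step 3

Remark: the target has no stereocentre and no E/Z-isomeric double bond. It is achiral, so its constitution alone defines the requested compound.

**Step 1**
Reactants: 1 prenyl bromide (1-bromo-3-methylbut-2-ene); 2 ethynylmagnesium bromide (0.5 M in THF)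
Product: 3 5-methylhex-4-en-1-yne
Conditions: 2 (1.3 equiv), CuCl (5 mol %), THF, 0 °C → rt; fractional distillation
Reagents that add atoms: none
Why: This is a copper-catalysed allyl–alkynyl coupling of an alkynyl Grignard reagent, which with prenyl halides should occur at the unhindered primary carbon and give the skipped enyne.

**Step 2**
Reactants: 3 5-methylhex-4-en-1-yne
Product: 6 triisopropyl[(5-methylhex-4-en-1-yn-1-yl)oxy]silane, via lithium acetylide 4 (not isolated), via lithium ynolate 5 (not isolated)
Conditions: n-BuLi, THF, −78 °C; t-BuOOLi (t-BuOOH + LiHMDS, THF, −78 °C), −78 → 0 °C; TIPSOTf, −78 → 0 °C; hexane extraction, deactivated silica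
Reagents that add atoms: tert-butyl hydroperoxide CC(C)(C)OO; triisopropylsilyl triflate CC(C)[Si](C(C)C)(C(C)C)OS(=O)(=O)C(F)(F)F
Why: This is the known conversion of terminal alkynes into siloxyalkynes, in which the acetylide attacks the O–O bond of lithium tert-butyl peroxide to give the ynolate and the bulky silyl triflate traps it on oxygen rather than carbon.

**Step 3**
Reactants: 6 triisopropyl[(5-methylhex-4-en-1-yn-1-yl)oxy]silane; 7 3-ethoxycyclobut-2-en-1-one
Product: 12 5-ethoxy-2-(3-methylbut-2-en-1-yl)-3-(triisopropylsilyloxy)phenol, via vinylketene 8 (not isolated), via vinylcyclobutenone 9 (not isolated), via dienylketene 10 (not isolated), via cyclohexadienone 11 (not isolated)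
Conditions: 6 (1.3 equiv), toluene, 110 °C, slow addition of 7, Ar
Reagents that add atoms: none
Why: Heat opens 7 by a 4π electrocyclic cleavage of its C1–C4 bond to vinylketene 8, the electron-rich alkyne 6 adds across the ketene C=C in a [2+2] reaction to give 9 (new bonds C8a–C8 and C7–C6), and 9 opens again (4π) to dienylketene 10. Ring A is then closed by a thermal disrotatory 6π electrocyclisation of 10 (bond C8a–C4a), and enolisation of dienone 11 gives the phenol. This is the Danheiser benzannulation, whose siloxyalkyne variant is an established route to resorcinol monosilyl ethers and which is also known for ynol ethers carrying an allylic side chain. No lasting stereocentre is formed, since the sp3 ring carbon of 9 is racemic and vanishes on ring opening. The selectivity needed is the orientation of the [2+2] step: oxygen donation makes the prenyl-bearing alkyne carbon the nucleophile, it attacks the ketene carbonyl carbon, and prenyl therefore ends up between the new free OH (future O1) and OTIPS (O7) with OEt (O5) on the far side. The ynol ether is far more nucleophilic than the prenyl alkene, and slow addition of 7 to excess 6 should limit ketene oligomerisation and acylation of the product phenol.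

**Step 4**
Reactants: 12 5-ethoxy-2-(3-methylbut-2-en-1-yl)-3-(triisopropylsilyloxy)phenol
Product: 13 6-ethoxy-2-hydroxy-3-(3-methylbut-2-en-1-yl)-4-(triisopropylsilyloxy)benzaldehyde
Conditions: MgCl2, Et3N, (CH2O)n, MeCN, reflux; cold dilute HCl work-up
Reagents that add atoms: paraformaldehyde (as formaldehyde) C=O
Why: In the Casnati–Skattebøl ortho-formylation the magnesium phenoxide delivers formaldehyde only to an ortho carbon, so with C8 blocked by prenyl only C4a can react, and a second formaldehyde oxidises the hydroxymethyl stage by hydride transfer.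

**Step 5**
Reactants: 14 hydroquinone; 15 trichloroethylene
Product: 17 4-{[(E)-1,2-dichloroethenyl]oxy}phenol, via dichloroacetylene 16 (not isolated)
Conditions: 14 (3 equiv), K2CO3, DMF, 70 °C, Ar
Reagents that add atoms: none
Why: This is the known aryl dichlorovinyl ether synthesis, in which base eliminates HCl from 15 and phenoxide adds anti to the dichloroacetylene, which sets the E geometry, while excess hydroquinone favours mono-etherification.

**Step 6**
Reactants: 17 4-{[(E)-1,2-dichloroethenyl]oxy}phenol
Product: 18 (4-{[(E)-1,2-dichloroethenyl]oxy}phenoxy)triisopropylsilane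
Conditions: TIPSCl, imidazole, DMF, rt
Reagents that add atoms: triisopropylsilyl chloride CC(C)[Si](Cl)(C(C)C)C(C)C
Why: Standard imidazole-promoted silylation of a phenol gives a group that tolerates n-BuLi at low temperature and leaves with the O7 silyl group in the final step.

**Step 7**
Reactants: 18 (4-{[(E)-1,2-dichloroethenyl]oxy}phenoxy)triisopropylsilane; 13 6-ethoxy-2-hydroxy-3-(3-methylbut-2-en-1-yl)-4-(triisopropylsilyloxy)benzaldehyde
Product: 21 rac-1-[6-ethoxy-2-hydroxy-3-(3-methylbut-2-en-1-yl)-4-(triisopropylsilyloxy)phenyl]-3-[4-(triisopropylsilyloxy)phenoxy]prop-2-yn-1-ol, via chloroalkynyl ether 19 (not isolated), via lithium aryloxyacetylide 20 (not isolated)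
Conditions: 18 (2.5 equiv), n-BuLi (5.0 equiv), THF, −78 → −40 °C; 13, −78 → −20 °C; pH 7 buffer; used crude
Reagents that add atoms: none
Why: Vinyl deprotonation, loss of LiCl and Cl–Li exchange turn the dichlorovinyl ether into the lithium alkynyl ether (the known dichlorovinyl ether route), one equivalent of which deprotonates the phenol while the next adds 1,2 to the aldehyde, and the racemic carbinol centre is erased in step 8.

**Step 8**
Reactants: 21 the propargylic carbinol of step 7
Product: 22 1-[6-ethoxy-2-hydroxy-3-(3-methylbut-2-en-1-yl)-4-(triisopropylsilyloxy)phenyl]-3-[4-(triisopropylsilyloxy)phenoxy]prop-2-yn-1-one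
Conditions: activated MnO2, 4 Å MS, CH2Cl2, rt
Reagents that add atoms: none
Why: Neutral heterogeneous MnO2 oxidation is selective for benzylic–propargylic alcohols and should spare the ynol ether, the prenyl alkene and the silyl ethers, while the sieves take up the water formed.

**Step 9**
Reactants: 22 the o-hydroxyaryl aryloxy-ynone of step 8
Product: 23 5-ethoxy-8-(3-methylbut-2-en-1-yl)-7-(triisopropylsilyloxy)-2-[4-(triisopropylsilyloxy)phenoxy]-4H-chromen-4-one
Conditions: K2CO3 (0.2 equiv), dry acetone, rt
Reagents that add atoms: none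
Why: Proposed new method: the phenoxide of 22 should attack the aryloxy-bearing alkyne carbon (6-endo-dig oxa-Michael addition, then protonation at C3), because carbonyl withdrawal and aryloxy donation polarise the triple bond in the same sense, which makes C2 the only electrophilic alkyne carbon and leaves the 5-exo (aurone) mode electronically mismatched; the closest known reaction types are the base-mediated cyclisation of o-hydroxyaryl alkyl- and aryl-ynones to chromones and flavones and the intermolecular addition of O- and N-nucleophiles to the β-carbon of alkoxyethynyl ketones, whereas ring closure onto an aryloxy-substituted ynone appears to be without direct precedent.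

**Step 10**
Reactants: 23 the 5-ethoxychromone of step 9
Product: 25 5-hydroxy-8-(3-methylbut-2-en-1-yl)-7-(triisopropylsilyloxy)-2-[4-(triisopropylsilyloxy)phenoxy]-4H-chromen-4-one, via dichloroboron chelate 24 (not isolated)
Conditions: BCl3 (2.5 equiv), CH2Cl2, −78 → 0 °C; cold aq. NaHCO3
Reagents that add atoms: none
Why: In this classical BCl3 cleavage of a 5-alkoxychromone, boron chelated between C4=O and O5 activates the only alkyl aryl ether present for chloride attack, and with O7 still silylated and no protic acid released before the basic quench the prenyl group has no partner for chroman formation.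

**Step 11**
Reactants: 25 the 5-hydroxy bis-silyl chromone of step 10
Product: 26 Epimedonin G, 5,7-dihydroxy-2-(4-hydroxyphenoxy)-8-(3-methylbut-2-en-1-yl)-4H-chromen-4-one
Conditions: TBAF, AcOH (1:1, 2.5 equiv each), THF, 0 °C
Reagents that add atoms: none
Why: Buffered fluoride cleaves both aryl silyl ethers, and the acetic acid keeps the medium nearly neutral so that neither addition–elimination at C2 nor prenyl cyclisation should intervene.

**Compound list**
1 | prenyl bromide (1-bromo-3-methylbut-2-ene) | CC(C)=CCBr | starting material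
2 | ethynylmagnesium bromide | C#C[Mg]Br | starting material
3 | 5-methylhex-4-en-1-yne | C#CCC=C(C)C | intermediate
4 | lithium 5-methylhex-4-en-1-yn-1-ide (in situ) | [Li]C#CCC=C(C)C | intermediate
5 | lithium 5-methylhex-4-en-1-yn-1-olate (in situ) | [Li]OC#CCC=C(C)C | intermediate
6 | triisopropyl[(5-methylhex-4-en-1-yn-1-yl)oxy]silane | CC(C)=CCC#CO[Si](C(C)C)(C(C)C)C(C)C | intermediate
7 | 3-ethoxycyclobut-2-en-1-one | CCOC1=CC(=O)C1 | starting material
8 | 3-ethoxybuta-1,3-dien-1-one, the vinylketene (in situ) | C=C(OCC)C=C=O | intermediate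
9 | rac-4-(1-ethoxyethenyl)-2-prenyl-3-(triisopropylsilyloxy)cyclobut-2-en-1-one (in situ) | CCOC(=C)C1C(=O)C(CC=C(C)C)=C1O[Si](C(C)C)(C(C)C)C(C)C | intermediate
10 | 5-ethoxy-2-prenyl-3-(triisopropylsilyloxy)hexa-1,3,5-trien-1-one, ketene and vinyl termini cis (in situ) | O=C=C(CC=C(C)C)/C(O[Si](C(C)C)(C(C)C)C(C)C)=C\C(=C)OCC | intermediate
11 | 5-ethoxy-2-prenyl-3-(triisopropylsilyloxy)cyclohexa-2,4-dien-1-one (in situ) | CCOC1=CC(O[Si](C(C)C)(C(C)C)C(C)C)=C(CC=C(C)C)C(=O)C1 | intermediate
12 | 5-ethoxy-2-(3-methylbut-2-en-1-yl)-3-(triisopropylsilyloxy)phenol | CC(C)=CCc1c(O)cc(OCC)cc1O[Si](C(C)C)(C(C)C)C(C)C | intermediate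
13 | 6-ethoxy-2-hydroxy-3-(3-methylbut-2-en-1-yl)-4-(triisopropylsilyloxy)benzaldehyde | CC(C)=CCc1c(O)c(C=O)c(OCC)cc1O[Si](C(C)C)(C(C)C)C(C)C | intermediate
14 | hydroquinone | Oc1ccc(O)cc1 | starting material
15 | trichloroethylene | ClC=C(Cl)Cl | starting material
16 | dichloroacetylene (in situ) | ClC#CCl | intermediate
17 | 4-{[(E)-1,2-dichloroethenyl]oxy}phenol | Oc1ccc(O/C(Cl)=C\Cl)cc1 | intermediate
18 | (4-{[(E)-1,2-dichloroethenyl]oxy}phenoxy)triisopropylsilane | CC(C)[Si](Oc1ccc(O/C(Cl)=C\Cl)cc1)(C(C)C)C(C)C | intermediate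
19 | {4-[(chloroethynyl)oxy]phenoxy}triisopropylsilane (in situ) | ClC#COc1ccc(O[Si](C(C)C)(C(C)C)C(C)C)cc1 | intermediate
20 | lithium [4-(triisopropylsilyloxy)phenoxy]ethynide (in situ) | [Li]C#COc1ccc(O[Si](C(C)C)(C(C)C)C(C)C)cc1 | intermediate
21 | rac-1-[6-ethoxy-2-hydroxy-3-prenyl-4-(triisopropylsilyloxy)phenyl]-3-[4-(triisopropylsilyloxy)phenoxy]prop-2-yn-1-ol | CC(C)=CCc1c(O)c(C(O)C#COc2ccc(O[Si](C(C)C)(C(C)C)C(C)C)cc2)c(OCC)cc1O[Si](C(C)C)(C(C)C)C(C)C | intermediate
22 | 1-[6-ethoxy-2-hydroxy-3-prenyl-4-(triisopropylsilyloxy)phenyl]-3-[4-(triisopropylsilyloxy)phenoxy]prop-2-yn-1-one | CC(C)=CCc1c(O)c(C(=O)C#COc2ccc(O[Si](C(C)C)(C(C)C)C(C)C)cc2)c(OCC)cc1O[Si](C(C)C)(C(C)C)C(C)C | intermediate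
23 | 5-ethoxy-8-prenyl-7-(triisopropylsilyloxy)-2-[4-(triisopropylsilyloxy)phenoxy]-4H-chromen-4-one | CC(C)=CCc1c(O[Si](C(C)C)(C(C)C)C(C)C)cc(OCC)c2c(=O)cc(Oc3ccc(O[Si](C(C)C)(C(C)C)C(C)C)cc3)oc12 | intermediate
24 | 5-O-dichloroboryl chelate of 25 (in situ) | CC(C)=CCc1c(O[Si](C(C)C)(C(C)C)C(C)C)cc(OB(Cl)Cl)c2c(=O)cc(Oc3ccc(O[Si](C(C)C)(C(C)C)C(C)C)cc3)oc12 | intermediate
25 | 5-hydroxy-8-prenyl-7-(triisopropylsilyloxy)-2-[4-(triisopropylsilyloxy)phenoxy]-4H-chromen-4-one | CC(C)=CCc1c(O[Si](C(C)C)(C(C)C)C(C)C)cc(O)c2c(=O)cc(Oc3ccc(O[Si](C(C)C)(C(C)C)C(C)C)cc3)oc12 | intermediate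
26 | Epimedonin G | CC(C)=CCc1c(O)cc(O)c2c(=O)cc(Oc3ccc(O)cc3)oc12 | target

**Total step count:** 11. **Longest linear sequence:** 9 (steps 1–4 and 7–11). Steps 5 and 6 form the side branch.

**Steps most likely to fail**

*Step 9 (labelled step).*
- Risk: traces of water may hydrate the push–pull triple bond, or a second addition at C2 may expel aryloxide, faster than the ring closes.
- Fallback: known chemistry in which the C2–OAr bond is made last by addition–elimination. It sets out from aldehyde 13, with hydroquinone 14 supplying the phenol partner, and rejoins the route at chromone 23.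
- Excess MeMgBr (THF, 0 °C) should give the 1-arylethanol F1, and MnO2 should give the o-hydroxyacetophenone F2. CS2 and t-BuOK in THF close the ring to the 4-hydroxychromene-2-thione F3. S-methylation (MeI, K2CO3, acetone) gives the 2-(methylsulfanyl)chromone F4.
- H2O2 in hexafluoroisopropanol oxidises sulfides but leaves isolated alkenes alone, and should give the sulfoxide F5.
- 4-(Triisopropylsilyloxy)phenol F6 (from 14, TIPSCl, imidazole) then displaces the sulfinyl group (K2CO3, DMF, rt). This is the established entry to 2-aryloxychromones.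

*Step 3 (key step).*
- Risk: the vinylogous-ester stabilisation of 7 may raise the ring-opening temperature above what 6 tolerates, where it undergoes a 1,3-silyl shift to a silylketene. The ketene may also be lost by oligomerisation or by acylating the product phenol.
- Fallback: ring A is bought, and symmetry replaces the cascade. It sets out from prenyl bromide 1 and rejoins the route at phenol 12.
- Purchased phloroglucinol F7 is mono-etherified (EtOH, HCl) to 5-ethoxyresorcinol F8 and protected (MOMCl, i-Pr2NEt) as the bis-MOM ether F9.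
- Lithiation at the carbon flanked by both MOM ethers (n-BuLi, THF, 0 °C), transmetalation with CuI and alkylation with 1 should give the prenylated bis-MOM ether F10.
- Mild acidic methanolysis frees 5-ethoxy-2-prenylresorcinol F11. Its two hydroxyls are equivalent, so one equivalent of TIPSCl with imidazole leads to 12.

*Step 7.*
- Risk: addition to the phenoxide-deactivated, doubly ortho-substituted aldehyde may be sluggish. The very electron-rich ynol-ether carbinol may also ionise or undergo Meyer–Schuster rearrangement during work-up.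
- Fallback: acylation replaces addition and oxidation, so no carbinol is formed. It sets out from aldehyde 13, uses acetylide 20 made from 18 as in step 7, and rejoins the route at ynone 22, so step 8 drops out.
- Pinnick oxidation (NaClO2, NaH2PO4, large excess of 2-methylbut-2-ene, t-BuOH/H2O) should give the salicylic acid F12. Acetone, SOCl2 and DMAP in DME tie acid and phenol together as the 2,2-dimethylbenzodioxinone F13.
- Acetylide 20 (1.1 equiv, THF, −78 °C) adds once to the ring carbonyl of F13. Collapse of the hemiketal on work-up delivers 22.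

**Further compounds**
F1 | step 9 | rac-1-[6-ethoxy-2-hydroxy-3-prenyl-4-(triisopropylsilyloxy)phenyl]ethanol | CC(C)=CCc1c(O)c(C(C)O)c(OCC)cc1O[Si](C(C)C)(C(C)C)C(C)C
F2 | step 9 | 1-[6-ethoxy-2-hydroxy-3-prenyl-4-(triisopropylsilyloxy)phenyl]ethanone | CC(C)=CCc1c(O)c(C(C)=O)c(OCC)cc1O[Si](C(C)C)(C(C)C)C(C)C
F3 | step 9 | 5-ethoxy-4-hydroxy-8-prenyl-7-(triisopropylsilyloxy)-2H-chromene-2-thione | CC(C)=CCc1c(O[Si](C(C)C)(C(C)C)C(C)C)cc(OCC)c2c(O)cc(=S)oc12
F4 | step 9 | 5-ethoxy-2-(methylsulfanyl)-8-prenyl-7-(triisopropylsilyloxy)-4H-chromen-4-one | CC(C)=CCc1c(O[Si](C(C)C)(C(C)C)C(C)C)cc(OCC)c2c(=O)cc(SC)oc12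
F5 | step 9 | rac-5-ethoxy-2-(methylsulfinyl)-8-prenyl-7-(triisopropylsilyloxy)-4H-chromen-4-one | CC(C)=CCc1c(O[Si](C(C)C)(C(C)C)C(C)C)cc(OCC)c2c(=O)cc(S(C)=O)oc12
F6 | step 9 | 4-(triisopropylsilyloxy)phenol | Oc1ccc(O[Si](C(C)C)(C(C)C)C(C)C)cc1
F7 | step 3 | phloroglucinol (purchased) | Oc1cc(O)cc(O)c1
F8 | step 3 | 5-ethoxybenzene-1,3-diol | CCOc1cc(O)cc(O)c1
F9 | step 3 | 1-ethoxy-3,5-bis(methoxymethoxy)benzene | CCOc1cc(OCOC)cc(OCOC)c1
F10 | step 3 | 5-ethoxy-1,3-bis(methoxymethoxy)-2-(3-methylbut-2-en-1-yl)benzene | CCOc1cc(OCOC)c(CC=C(C)C)c(OCOC)c1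
F11 | step 3 | 5-ethoxy-2-(3-methylbut-2-en-1-yl)benzene-1,3-diol | CCOc1cc(O)c(CC=C(C)C)c(O)c1
F12 | step 7 | 6-ethoxy-2-hydroxy-3-prenyl-4-(triisopropylsilyloxy)benzoic acid | CC(C)=CCc1c(O)c(C(=O)O)c(OCC)cc1O[Si](C(C)C)(C(C)C)C(C)C
F13 | step 7 | 5-ethoxy-2,2-dimethyl-8-prenyl-7-(triisopropylsilyloxy)-4H-1,3-benzodioxin-4-one | CC(C)=CCc1c(O[Si](C(C)C)(C(C)C)C(C)C)cc(OCC)c2c1OC(C)(C)OC2=O
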